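**Retrosynthetic overview** (ring A = the cyclopentane, ring B = the cyclopentenone)
1. Target 21 ⇐ tertiary dienol 20 (perhydrolysis) ⇐ diol 19 (acetylation); ring B ⇐ ring-closing metathesis of vinyl ketone 18 ⇐ vinyl addition to δ-lactone 17.
2. Diene side chain ⇐ Suzuki coupling of alkenyl boronate 13 with iodide 16; the boronate ⇐ methyl ketone 9 (boron-Wittig).
3. Key step: Ireland–Claisen [3,3] rearrangement of (E)-crotyl ester 10 makes the C–C bond between the two ring-B stereocentres; the new carboxylate opens the spiro-epoxide to the cis-fused lactone 13.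
4. Ring A ⇐ 5-exo enolate alkylation of allylic chloride 7; its five carbons, the CH2O carbon, the acetic arm, the acetyl group and the one bought stereocentre all come from (S)-limonene by ozonolysis.
5. Ring order: ring A (step 5), temporary lactone (step 8), ring B last (step 12).

Assumption: the target is taken as drawn, i.e. a (1R,2S,4S)-cyclopentane carrying a cis-(1S,5R)-5-methyl-2-oxocyclopent-3-enyl group; (S)-(−)-limonene is the only chiral starting material.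

Step 1
Reactants: 1 (S)-(−)-limonene
Product: 3 (3S)-6-oxo-3-(prop-1-en-2-yl)heptanal, via ozonide 2 (not isolated)
Conditions: O3 (1.0 equiv), CH2Cl2, −78 °C; then Me2S, −78 °C to rt
Reagents that add atoms: ozone, O=[O+][O-]
Why: Ozonolysis with reductive work-up, in which the trisubstituted ring alkene reacts faster than the isopropenyl group, so one equivalent of O3 opens the ring and leaves the bought stereocentre (later C2 of ring A) untouched.

Step 2
Reactants: 3 (3S)-6-oxo-3-(prop-1-en-2-yl)heptanal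
Product: 4 (3S)-6-oxo-3-(prop-1-en-2-yl)heptanoic acid
Conditions: NaClO2, NaH2PO4, 2-methylbut-2-ene, t-BuOH/H2O, 0 °C to rt
Reagents that add atoms: sodium chlorite, [Na+].[O-]Cl=O
Why: Pinnick oxidation converts only the aldehyde into the acid (the scavenger protects the isopropenyl group) and touches neither the ketone nor the stereocentre.

Step 3
Reactants: 4 (3S)-6-oxo-3-(prop-1-en-2-yl)heptanoic acid; 5 (E)-but-2-en-1-ol
Product: 6 (E)-but-2-en-1-yl (3S)-6-oxo-3-(prop-1-en-2-yl)heptanoate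
Conditions: DCC, DMAP (cat.), CH2Cl2, 0 °C to rt
Reagents that add atoms: none
Why: Steglich esterification installs the (E)-crotyl group that later serves as the allyl half of the sigmatropic rearrangement, and no stereocentre is involved.

Step 4
Reactants: 6 (E)-but-2-en-1-yl (3S)-6-oxo-3-(prop-1-en-2-yl)heptanoate
Product: 7 (E)-but-2-en-1-yl (3S)-3-(3-chloroprop-1-en-2-yl)-6-oxoheptanoate
Conditions: Ca(OCl)2, CO2 (solid), CH2Cl2/H2O, 0 °C
Reagents that add atoms: calcium hypochlorite, [Ca+2].[O-]Cl.[O-]Cl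
Why: Ene-type allylic chlorination by HOCl, in which the electron-rich 1,1-disubstituted isopropenyl alkene reacts much faster than the crotyl alkene (deactivated by its allylic acyloxy group) and gives the 2-(chloromethyl)allyl unit.

Step 5
Reactants: 7 (E)-but-2-en-1-yl (3S)-3-(3-chloroprop-1-en-2-yl)-6-oxoheptanoate
Product: 8 (E)-but-2-en-1-yl 2-[(1S,4S)-4-acetyl-2-methylidenecyclopentyl]acetate
Conditions: KOtBu (1.05 equiv), THF/t-BuOH, −20 °C to rt
Reagents that add atoms: none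
Why: Intramolecular enolate C-alkylation (5-exo-tet) forms ring A, and under the equilibrating base the acetyl-bearing centre settles cis to the side arm fixed by limonene (both substituents pseudo-equatorial, about 3:1 expected, the trans epimer is re-equilibrated), giving the (1S,4S) isomer.

Step 6
Reactants: 8 (E)-but-2-en-1-yl 2-[(1S,4S)-4-acetyl-2-methylidenecyclopentyl]acetate
Product: 9 (E)-but-2-en-1-yl 2-[(3R,4S,6S)-6-acetyl-1-oxaspiro[2.4]heptan-4-yl]acetate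
Conditions: mCPBA (1.05 equiv), CH2Cl2, 0 °C
Reagents that add atoms: 3-chloroperbenzoic acid, OOC(=O)c1cccc(Cl)c1
Why: Prilezhaev epoxidation of the exocyclic alkene (more nucleophilic than the acyloxy-deactivated crotyl alkene) occurs on the face opposite to the neighbouring acetic side arm, which sets the future tertiary C–O bond trans to that arm (3R).

Step 7
Reactants: 9 (E)-but-2-en-1-yl 2-[(3R,4S,6S)-6-acetyl-1-oxaspiro[2.4]heptan-4-yl]acetate
Product: 10 (E)-but-2-en-1-yl 2-[(3R,4S,6S)-6-[(E)-1-(4,4,5,5-tetramethyl-1,3,2-dioxaborolan-2-yl)prop-1-en-2-yl]-1-oxaspiro[2.4]heptan-4-yl]acetate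
Conditions: CH2(Bpin)2, lithium 2,2,6,6-tetramethylpiperidide (LiTMP), THF, 0 °C; then 9, −78 °C to rt
Reagents that add atoms: bis(4,4,5,5-tetramethyl-1,3,2-dioxaborolan-2-yl)methane, CC1(C)OB(CB2OC(C)(C)C(C)(C)O2)OC1(C)C
Why: Boron-Wittig olefination, in which the lithiated geminal bis(boronate) adds to the methyl ketone faster than to the ester or epoxide and B–O elimination puts boron trans to the bulky ring (E), which also removes the epimerisable α-keto centre.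

Step 8
Reactants: 10 (E)-but-2-en-1-yl 2-[(3R,4S,6S)-6-[(E)-1-(4,4,5,5-tetramethyl-1,3,2-dioxaborolan-2-yl)prop-1-en-2-yl]-1-oxaspiro[2.4]heptan-4-yl]acetate
Product: 13 (4S,4aS,6S,7aR)-4-[(2R)-but-3-en-2-yl]-7a-hydroxy-6-[(E)-1-(4,4,5,5-tetramethyl-1,3,2-dioxaborolan-2-yl)prop-1-en-2-yl]hexahydrocyclopenta[c]pyran-3(1H)-one, via silyl ketene acetal 11 (not isolated), via epoxy acid 12 (not isolated)
Conditions: LiN(iPr)2, Me3SiCl, THF, −78 °C to rt; then aq. NaHCO3, 40 °C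
Reagents that add atoms: chlorotrimethylsilane, C[Si](C)(C)Cl
Why: Ireland–Claisen [3,3]-sigmatropic rearrangement, in which LiN(iPr)2 in THF gives the ketene acetal with the ring cis to the crotyloxy oxygen, the chair transition state with the (E)-crotyl methyl equatorial gives the anti (2S,3R) acid, the allyl unit adds to the enolate face anti to the quaternary epoxide carbon of ring A (allylic-strain control by the limonene-derived centre), and the freed carboxylate opens the epoxide at its CH2 carbon to the cis-fused δ-lactone without touching the tertiary C–O bond.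

Step 9
Reactants: 14 2-methylbut-3-yn-2-ol
Product: 16 (E)-4-iodo-2-methylbut-3-en-2-ol, via vinylstannane 15 (not isolated)
Conditions: Bu3SnH, PdCl2(PPh3)2 (2 mol%), THF, 0 °C to rt; then I2, CH2Cl2, 0 °C
Reagents that add atoms: tributyltin hydride, CCCC[SnH](CCCC)CCCC; iodine, [I][I]
Why: Palladium-catalysed syn hydrostannation places tin on the terminal carbon of the hindered propargylic alcohol and iododestannylation with retention gives the (E)-iodide, with no stereocentre involved.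

Step 10
Reactants: 13 (4S,4aS,6S,7aR)-4-[(2R)-but-3-en-2-yl]-7a-hydroxy-6-[(E)-1-(4,4,5,5-tetramethyl-1,3,2-dioxaborolan-2-yl)prop-1-en-2-yl]hexahydrocyclopenta[c]pyran-3(1H)-one; 16 (E)-4-iodo-2-methylbut-3-en-2-ol
Product: 17 (4S,4aS,6S,7aR)-4-[(2R)-but-3-en-2-yl]-7a-hydroxy-6-[(2E,4E)-6-hydroxy-6-methylhepta-2,4-dien-2-yl]hexahydrocyclopenta[c]pyran-3(1H)-one
Conditions: PdCl2(dppf) (5 mol%), K3PO4, THF/H2O (10:1), 40 °C; work-up at pH 4
Reagents that add atoms: none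
Why: Suzuki–Miyaura coupling joins the two alkenyl partners with retention of both double-bond geometries to give the (2E,4E)-diene, and the stereocentres are not involved.

Step 11
Reactants: 17 (4S,4aS,6S,7aR)-4-[(2R)-but-3-en-2-yl]-7a-hydroxy-6-[(2E,4E)-6-hydroxy-6-methylhepta-2,4-dien-2-yl]hexahydrocyclopenta[c]pyran-3(1H)-one
Product: 18 (4S,5R)-4-[(1S,2R,4S)-2-hydroxy-2-(hydroxymethyl)-4-[(2E,4E)-6-hydroxy-6-methylhepta-2,4-dien-2-yl]cyclopentyl]-5-methylhepta-1,6-dien-3-one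
Conditions: CH2=CHMgBr (4 equiv), CeCl3, THF, −78 °C; aq. NH4Cl
Reagents that add atoms: vinylmagnesium bromide, C=C[Mg]Br
Why: Addition of the weakly basic vinylcerium reagent to the lactone carbonyl stops at the tetrahedral hemiketal alkoxide at low temperature, so one vinyl group is delivered and work-up releases the vinyl ketone and the primary alcohol without epimerising the α-centre.

Step 12
Reactants: 18 (4S,5R)-4-[(1S,2R,4S)-2-hydroxy-2-(hydroxymethyl)-4-[(2E,4E)-6-hydroxy-6-methylhepta-2,4-dien-2-yl]cyclopentyl]-5-methylhepta-1,6-dien-3-one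
Product: 19 (4R,5S)-5-[(1S,2R,4S)-2-hydroxy-2-(hydroxymethyl)-4-[(2E,4E)-6-hydroxy-6-methylhepta-2,4-dien-2-yl]cyclopentyl]-4-methylcyclopent-2-en-1-one
Conditions: second-generation Grubbs catalyst RuCl2(=CHPh)(PCy3)(H2IMes) (5 mol%), CH2Cl2, 40 °C
Reagents that add atoms: none
Why: Ring-closing metathesis between the enone vinyl group and the terminal vinyl group (the hindered diene alkenes do not react) forms ring B under neutral conditions, so the anti acyclic pair becomes the cis-4,5-disubstituted cyclopentenone (4R,5S).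

Step 13
Reactants: 19 (4R,5S)-5-[(1S,2R,4S)-2-hydroxy-2-(hydroxymethyl)-4-[(2E,4E)-6-hydroxy-6-methylhepta-2,4-dien-2-yl]cyclopentyl]-4-methylcyclopent-2-en-1-one
Product: 20 [(1R,2S,4S)-1-hydroxy-4-[(2E,4E)-6-hydroxy-6-methylhepta-2,4-dien-2-yl]-2-[(1S,5R)-5-methyl-2-oxocyclopent-3-en-1-yl]cyclopentyl]methyl acetate
Conditions: Ac2O, pyridine, CH2Cl2, 0 °C
Reagents that add atoms: acetic anhydride, CC(=O)OC(C)=O
Why: Acetylation is selective for the single primary alcohol over the two tertiary ones and is mild enough to leave the epimerisable centre next to the ketone unchanged.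

Step 14
Reactants: 20 [(1R,2S,4S)-1-hydroxy-4-[(2E,4E)-6-hydroxy-6-methylhepta-2,4-dien-2-yl]-2-[(1S,5R)-5-methyl-2-oxocyclopent-3-en-1-yl]cyclopentyl]methyl acetate
Product: 21 [(1R,2S,4S)-1-hydroxy-4-[(2E,4E)-6-hydroperoxy-6-methylhepta-2,4-dien-2-yl]-2-[(1S,5R)-5-methyl-2-oxocyclopent-3-en-1-yl]cyclopentyl]methyl acetate
Conditions: 50% aq. H2O2, H2SO4 (cat.), Et2O, 0 °C
Reagents that add atoms: hydrogen peroxide, OO
Why: Acid-catalysed perhydrolysis (SN1), in which only the tertiary dienylic alcohol ionises and H2O2 traps the delocalised cation at its less hindered dimethyl-substituted end, keeping the conjugated (2E,4E)-diene and affecting no stereocentre.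

**Compound list**
1 | (S)-(−)-limonene, (4S)-1-methyl-4-(prop-1-en-2-yl)cyclohex-1-ene | CC1=CC[C@H](CC1)C(C)=C | starting material
2 | (4S)-1-methyl-4-(prop-1-en-2-yl)-7,8,9-trioxabicyclo[4.2.1]nonane (ozonide of the ring alkene, epimer mixture at the two ozonide carbons) | CC12CC[C@H](C(C)=C)CC(OO1)O2 | intermediate
3 | (3S)-6-oxo-3-(prop-1-en-2-yl)heptanal | O=CC[C@H](CCC(C)=O)C(C)=C | intermediate
4 | (3S)-6-oxo-3-(prop-1-en-2-yl)heptanoic acid | OC(=O)C[C@H](CCC(C)=O)C(C)=C | intermediate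
5 | (E)-but-2-en-1-ol | C/C=C/CO | starting material
6 | (E)-but-2-en-1-yl (3S)-6-oxo-3-(prop-1-en-2-yl)heptanoate | C/C=C/COC(=O)C[C@H](CCC(C)=O)C(C)=C | intermediate
7 | (E)-but-2-en-1-yl (3S)-3-(3-chloroprop-1-en-2-yl)-6-oxoheptanoate | C/C=C/COC(=O)C[C@H](CCC(C)=O)C(=C)CCl | intermediate
8 | (E)-but-2-en-1-yl 2-[(1S,4S)-4-acetyl-2-methylidenecyclopentyl]acetate | C/C=C/COC(=O)C[C@@H]1C[C@H](C(C)=O)CC1=C | intermediate
9 | (E)-but-2-en-1-yl 2-[(3R,4S,6S)-6-acetyl-1-oxaspiro[2.4]heptan-4-yl]acetate | C/C=C/COC(=O)C[C@@H]1C[C@H](C(C)=O)C[C@]13CO3 | intermediate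
10 | (E)-but-2-en-1-yl 2-[(3R,4S,6S)-6-[(E)-1-(4,4,5,5-tetramethyl-1,3,2-dioxaborolan-2-yl)prop-1-en-2-yl]-1-oxaspiro[2.4]heptan-4-yl]acetate | C/C=C/COC(=O)C[C@@H]1C[C@H](/C(C)=C/B2OC(C)(C)C(C)(C)O2)C[C@]13CO3 | intermediate
11 | (E)-trimethylsilyl ketene acetal of 10 (ring substituent cis to the crotyloxy oxygen) | C/C=C/CO/C(O[Si](C)(C)C)=C\[C@@H]1C[C@H](/C(C)=C/B2OC(C)(C)C(C)(C)O2)C[C@]13CO3 | intermediate
12 | (2S,3R)-3-methyl-2-[(3R,4S,6S)-6-[(E)-1-(4,4,5,5-tetramethyl-1,3,2-dioxaborolan-2-yl)prop-1-en-2-yl]-1-oxaspiro[2.4]heptan-4-yl]pent-4-enoic acid | OC(=O)[C@@H]([C@H](C)C=C)[C@@H]1C[C@H](/C(C)=C/B2OC(C)(C)C(C)(C)O2)C[C@]13CO3 | intermediate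
13 | (4S,4aS,6S,7aR)-4-[(2R)-but-3-en-2-yl]-7a-hydroxy-6-[(E)-1-(4,4,5,5-tetramethyl-1,3,2-dioxaborolan-2-yl)prop-1-en-2-yl]hexahydrocyclopenta[c]pyran-3(1H)-one | O=C1OC[C@@]2(O)C[C@@H](/C(C)=C/B3OC(C)(C)C(C)(C)O3)C[C@H]2[C@@H]1[C@H](C)C=C | intermediate
14 | 2-methylbut-3-yn-2-ol | CC(C)(O)C#C | starting material
15 | (E)-2-methyl-4-(tributylstannyl)but-3-en-2-ol | CCCC[Sn](CCCC)(CCCC)/C=C/C(C)(C)O | intermediate
16 | (E)-4-iodo-2-methylbut-3-en-2-ol | CC(C)(O)/C=C/I | intermediate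
17 | (4S,4aS,6S,7aR)-4-[(2R)-but-3-en-2-yl]-7a-hydroxy-6-[(2E,4E)-6-hydroxy-6-methylhepta-2,4-dien-2-yl]hexahydrocyclopenta[c]pyran-3(1H)-one | O=C1OC[C@@]2(O)C[C@@H](/C(C)=C/C=C/C(C)(C)O)C[C@H]2[C@@H]1[C@H](C)C=C | intermediate
18 | (4S,5R)-4-[(1S,2R,4S)-2-hydroxy-2-(hydroxymethyl)-4-[(2E,4E)-6-hydroxy-6-methylhepta-2,4-dien-2-yl]cyclopentyl]-5-methylhepta-1,6-dien-3-one | OC[C@@]1(O)C[C@@H](/C(C)=C/C=C/C(C)(C)O)C[C@H]1[C@@H](C(=O)C=C)[C@H](C)C=C | intermediate
19 | (4R,5S)-5-[(1S,2R,4S)-2-hydroxy-2-(hydroxymethyl)-4-[(2E,4E)-6-hydroxy-6-methylhepta-2,4-dien-2-yl]cyclopentyl]-4-methylcyclopent-2-en-1-one | OC[C@@]1(O)C[C@@H](/C(C)=C/C=C/C(C)(C)O)C[C@H]1[C@H]1C(=O)C=C[C@H]1C | intermediate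
20 | [(1R,2S,4S)-1-hydroxy-4-[(2E,4E)-6-hydroxy-6-methylhepta-2,4-dien-2-yl]-2-[(1S,5R)-5-methyl-2-oxocyclopent-3-en-1-yl]cyclopentyl]methyl acetate | CC(=O)OC[C@@]1(O)C[C@@H](/C(C)=C/C=C/C(C)(C)O)C[C@H]1[C@H]1C(=O)C=C[C@H]1C | intermediate
21 | [(1R,2S,4S)-1-hydroxy-4-[(2E,4E)-6-hydroperoxy-6-methylhepta-2,4-dien-2-yl]-2-[(1S,5R)-5-methyl-2-oxocyclopent-3-en-1-yl]cyclopentyl]methyl acetate | CC(=O)OC[C@@]1(O)C[C@@H](/C(C)=C/C=C/C(C)(C)OO)C[C@H]1[C@H]1C(=O)C=C[C@H]1C | target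

**Totals**
Total step count: 14. Longest linear sequence: 13 steps (steps 1–8 and 10–14; step 9 makes the coupling partner 16).

**The three steps most likely to fail**

Step 5 (cis/trans ratio at the acetyl-bearing carbon of ring A; it rests on a modest thermodynamic preference). The fallback sets out from 4 and comes back at 9, and makes this centre by hydrogenation instead of by the ring closure. Acid 4 is methylated (MeI, K2CO3, DMF) to methyl (3S)-6-oxo-3-(prop-1-en-2-yl)heptanoate F1, chlorinated as in step 4 to methyl (3S)-3-(3-chloroprop-1-en-2-yl)-6-oxoheptanoate F2, and dehydrogenated with 2-iodoxybenzoic acid (DMSO, 65 °C) to methyl (3R,4E)-3-(3-chloroprop-1-en-2-yl)-6-oxohept-4-enoate F3. PBu3 followed by brief KOH treatment closes ring A by a Morita–Baylis–Hillman-type cycloalkylation to methyl 2-[(1R)-3-acetyl-5-methylidenecyclopent-2-en-1-yl]acetate F4. mCPBA epoxidises the exocyclic alkene anti to the side arm to methyl 2-[(3R,4R)-6-acetyl-1-oxaspiro[2.4]hept-5-en-4-yl]acetate F5. H2 over Pd/C then adds to the enone face opposite the directly neighbouring side arm and gives only the cis isomer, methyl 2-[(3R,4S,6S)-6-acetyl-1-oxaspiro[2.4]heptan-4-yl]acetate F6. Bu2SnO-catalysed ester exchange with 5 (toluene, 90 °C, methanol distilled off) returns to 9.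

Step 8 (face selectivity of the rearrangement relies on one allylic stereocentre; the epoxide and boronate must survive the base). The fallback sets out from 10 and comes back at 19, and fixes the sense of the rearrangement by 1,3-chirality transfer from a secondary allylic ester. Bu2SnO-catalysed ester exchange of 10 in excess (2S,3E)-pent-3-en-2-ol (obtainable from ethyl (S)-lactate) gives (2S,3E)-pent-3-en-2-yl 2-[(3R,4S,6S)-6-[(E)-1-(4,4,5,5-tetramethyl-1,3,2-dioxaborolan-2-yl)prop-1-en-2-yl]-1-oxaspiro[2.4]heptan-4-yl]acetate F7. The same LiN(iPr)2/Me3SiCl protocol, now with the carbinol methyl group equatorial in the chair, gives after lactonisation (4S,4aS,6S,7aR)-7a-hydroxy-4-[(2R,3E)-pent-3-en-2-yl]-6-[(E)-1-(4,4,5,5-tetramethyl-1,3,2-dioxaborolan-2-yl)prop-1-en-2-yl]hexahydrocyclopenta[c]pyran-3(1H)-one F8. Suzuki coupling with 16 as in step 10 gives (4S,4aS,6S,7aR)-7a-hydroxy-6-[(2E,4E)-6-hydroxy-6-methylhepta-2,4-dien-2-yl]-4-[(2R,3E)-pent-3-en-2-yl]hexahydrocyclopenta[c]pyran-3(1H)-one F9. Vinyl addition as in step 11 gives (4S,5R,6E)-4-[(1S,2R,4S)-2-hydroxy-2-(hydroxymethyl)-4-[(2E,4E)-6-hydroxy-6-methylhepta-2,4-dien-2-yl]cyclopentyl]-5-methylocta-1,6-dien-3-one F10, and the metathesis of step 12 (propene is lost instead of ethene) returns to 19.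

Step 14 (the cation can also be trapped at its other end, and the acid may epimerise the cis-cyclopentenone). The fallback sets out from 13 and comes back at 21, and introduces the O–O bond by a singlet-oxygen ene reaction on a skipped diene. Suzuki coupling of 13 with 1-bromo-3-methylbut-2-ene (Pd(PPh3)4, K3PO4, THF/H2O) gives (4S,4aS,6S,7aR)-4-[(2R)-but-3-en-2-yl]-7a-hydroxy-6-[(2E)-6-methylhepta-2,5-dien-2-yl]hexahydrocyclopenta[c]pyran-3(1H)-one F11. Vinyl addition as in step 11 gives (4S,5R)-4-[(1S,2R,4S)-2-hydroxy-2-(hydroxymethyl)-4-[(2E)-6-methylhepta-2,5-dien-2-yl]cyclopentyl]-5-methylhepta-1,6-dien-3-one F12. Metathesis as in step 12 gives (4R,5S)-5-[(1S,2R,4S)-2-hydroxy-2-(hydroxymethyl)-4-[(2E)-6-methylhepta-2,5-dien-2-yl]cyclopentyl]-4-methylcyclopent-2-en-1-one F13, and acetylation as in step 13 gives [(1R,2S,4S)-1-hydroxy-4-[(2E)-6-methylhepta-2,5-dien-2-yl]-2-[(1S,5R)-5-methyl-2-oxocyclopent-3-en-1-yl]cyclopentyl]methyl acetate F14. Photo-oxygenation (O2, tetraphenylporphyrin, visible light, CH2Cl2, 0 °C; Schenck ene reaction) adds oxygen at the dimethyl-substituted carbon with transfer of the doubly allylic hydrogen and gives 21 with the new (E)-alkene; the regioisomeric secondary hydroperoxide has to be separated.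

**Further compounds**
F1 | step 5 | methyl (3S)-6-oxo-3-(prop-1-en-2-yl)heptanoate | COC(=O)C[C@H](CCC(C)=O)C(C)=C
F2 | step 5 | methyl (3S)-3-(3-chloroprop-1-en-2-yl)-6-oxoheptanoate | COC(=O)C[C@H](CCC(C)=O)C(=C)CCl
F3 | step 5 | methyl (3R,4E)-3-(3-chloroprop-1-en-2-yl)-6-oxohept-4-enoate | COC(=O)C[C@H](/C=C/C(C)=O)C(=C)CCl
F4 | step 5 | methyl 2-[(1R)-3-acetyl-5-methylidenecyclopent-2-en-1-yl]acetate | COC(=O)C[C@@H]1C=C(C(C)=O)CC1=C
F5 | step 5 | methyl 2-[(3R,4R)-6-acetyl-1-oxaspiro[2.4]hept-5-en-4-yl]acetate | COC(=O)C[C@@H]1C=C(C(C)=O)C[C@]13CO3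
F6 | step 5 | methyl 2-[(3R,4S,6S)-6-acetyl-1-oxaspiro[2.4]heptan-4-yl]acetate | COC(=O)C[C@@H]1C[C@H](C(C)=O)C[C@]13CO3
F7 | step 8 | (2S,3E)-pent-3-en-2-yl 2-[(3R,4S,6S)-6-[(E)-1-(4,4,5,5-tetramethyl-1,3,2-dioxaborolan-2-yl)prop-1-en-2-yl]-1-oxaspiro[2.4]heptan-4-yl]acetate | C/C=C/[C@H](C)OC(=O)C[C@@H]1C[C@H](/C(C)=C/B2OC(C)(C)C(C)(C)O2)C[C@]13CO3
F8 | step 8 | (4S,4aS,6S,7aR)-7a-hydroxy-4-[(2R,3E)-pent-3-en-2-yl]-6-[(E)-1-(4,4,5,5-tetramethyl-1,3,2-dioxaborolan-2-yl)prop-1-en-2-yl]hexahydrocyclopenta[c]pyran-3(1H)-one | O=C1OC[C@@]2(O)C[C@@H](/C(C)=C/B3OC(C)(C)C(C)(C)O3)C[C@H]2[C@@H]1[C@H](C)/C=C/C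
F9 | step 8 | (4S,4aS,6S,7aR)-7a-hydroxy-6-[(2E,4E)-6-hydroxy-6-methylhepta-2,4-dien-2-yl]-4-[(2R,3E)-pent-3-en-2-yl]hexahydrocyclopenta[c]pyran-3(1H)-one | O=C1OC[C@@]2(O)C[C@@H](/C(C)=C/C=C/C(C)(C)O)C[C@H]2[C@@H]1[C@H](C)/C=C/C
F10 | step 8 | (4S,5R,6E)-4-[(1S,2R,4S)-2-hydroxy-2-(hydroxymethyl)-4-[(2E,4E)-6-hydroxy-6-methylhepta-2,4-dien-2-yl]cyclopentyl]-5-methylocta-1,6-dien-3-one | OC[C@@]1(O)C[C@@H](/C(C)=C/C=C/C(C)(C)O)C[C@H]1[C@@H](C(=O)C=C)[C@H](C)/C=C/C
F11 | step 14 | (4S,4aS,6S,7aR)-4-[(2R)-but-3-en-2-yl]-7a-hydroxy-6-[(2E)-6-methylhepta-2,5-dien-2-yl]hexahydrocyclopenta[c]pyran-3(1H)-one | O=C1OC[C@@]2(O)C[C@@H](/C(C)=C/CC=C(C)C)C[C@H]2[C@@H]1[C@H](C)C=C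
F12 | step 14 | (4S,5R)-4-[(1S,2R,4S)-2-hydroxy-2-(hydroxymethyl)-4-[(2E)-6-methylhepta-2,5-dien-2-yl]cyclopentyl]-5-methylhepta-1,6-dien-3-one | OC[C@@]1(O)C[C@@H](/C(C)=C/CC=C(C)C)C[C@H]1[C@@H](C(=O)C=C)[C@H](C)C=C
F13 | step 14 | (4R,5S)-5-[(1S,2R,4S)-2-hydroxy-2-(hydroxymethyl)-4-[(2E)-6-methylhepta-2,5-dien-2-yl]cyclopentyl]-4-methylcyclopent-2-en-1-one | OC[C@@]1(O)C[C@@H](/C(C)=C/CC=C(C)C)C[C@H]1[C@H]1C(=O)C=C[C@H]1C
F14 | step 14 | [(1R,2S,4S)-1-hydroxy-4-[(2E)-6-methylhepta-2,5-dien-2-yl]-2-[(1S,5R)-5-methyl-2-oxocyclopent-3-en-1-yl]cyclopentyl]methyl acetate | CC(=O)OC[C@@]1(O)C[C@@H](/C(C)=C/CC=C(C)C)C[C@H]1[C@H]1C(=O)C=C[C@H]1C
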